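## Retrosynthetic overview

1. Feature: violacene has one cyclohexane ring. Its secondary chlorides on C2 and C4 are 1,3-related across the C3 methylene and lie between C1 (Cl, CH2Br) and quaternary C5 (CH3, chlorovinyl). A CHCl2 group leaves this pattern when its radical adds to a vinyl terminus and the new radical takes a chlorine atom back.
2. Endgame: CH2Br comes from CH2OH (Appel) and the chlorovinyl group from CHO (Takai). The C1–Cl/CH2OH pair comes from a spiro-oxirane opened by chloride with inversion, and the oxirane comes from C1=CH2 and so from a C1 ketone.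
3. Key disconnection: C2–C3 and C4–Cl of a 2,4-dichlorocyclohexanone lead back to an acyclic dichloromethyl ketone with vinyl, methyl and a masked aldehyde on C5. The only ring is formed here, in the 6-endo mode.
4. Precursor: CHCl2 is built from CH3 by two enol-silane chlorinations. C5 is set by a copper-catalysed enantioselective conjugate vinylation of an (E)-enone made by Horner–Wadsworth–Emmons olefination.

Key step: step 5

Numbering: ring atoms carry the violacene numbers throughout (C1 ends with Cl and CH2Br, C5 with CH3 and chlorovinyl).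

Assumption: precedent does not show which way the chiral carbene–copper catalyst will induce on this enone. The ligand antipode that gives the (S)-ketone is therefore used; both antipodes derive from commercial (R,R)- or (S,S)-1,2-diphenylethylenediamine.

## Route

Step 1
Reactants: 1 1,1-dimethoxypropan-2-one; 2 diethyl (2-oxopropyl)phosphonate
Product: 3 (3E)-5,5-dimethoxy-4-methylpent-3-en-2-one
Conditions: NaH (0.95 equiv), THF, 0 °C; then 1, 0 → 40 °C; E isomer purified by chromatography
Reagents that add atoms: none
Why: Horner–Wadsworth–Emmons olefination: the two α-alkoxy groups make ketone 1 electrophilic enough for the stabilised phosphonate anion, and the acetyl group should end trans to the branched acetal carbon (E), a geometry that is purified here because it decides the face selectivity of step 2.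

Step 2
Reactants: 3 (3E)-5,5-dimethoxy-4-methylpent-3-en-2-one; 4 vinylmagnesium bromide
Product: 6 (4S)-4-(dimethoxymethyl)-4-methylhex-5-en-2-one, via diisobutyl(vinyl)aluminium 5 (not isolated)
Conditions: 4, iBu2AlCl, THF/hexane, 0 °C, magnesium salts filtered off; then 3, CuCl (5 mol %), chiral sulfonate-bearing imidazolinium salt derived from 1,2-diphenylethylenediamine (5 mol %), NaOtBu (10 mol %), THF, −30 → 4 °C; aq. potassium sodium tartrate
Reagents that add atoms: diisobutylaluminium chloride, CC(C)C[Al](Cl)CC(C)C (aluminium part of 5 only)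
Why: N-heterocyclic-carbene–copper-catalysed enantioselective conjugate addition of an alkenylaluminium reagent to an acyclic (E)-β,β-disubstituted enone: the sp2 ligand passes from aluminium to copper ahead of isobutyl, and the chelating chiral carbene tells apart the enone faces flanked by CH3 and the branched CH(OMe)2 group, which sets quaternary C5.

Step 3
Reactants: 6 (4S)-4-(dimethoxymethyl)-4-methylhex-5-en-2-one
Product: 8 (4S)-1-chloro-4-(dimethoxymethyl)-4-methylhex-5-en-2-one, via kinetic trimethylsilyl enol ether 7 (not isolated)
Conditions: LiN(iPr)2, THF, −78 °C; Me3SiCl, −78 → 0 °C; pentane/cold aq. NaHCO3 wash, crude carried on; NCS, CH2Cl2, 0 → 23 °C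
Reagents that add atoms: N-chlorosuccinimide, O=C1CCC(=O)N1Cl; chlorotrimethylsilane, C[Si](C)(C)Cl (silyl group of 7 only)
Why: Kinetic deprotonation takes the open CH3 rather than the neopentyl CH2, and α-halogenation of the resulting silyl enol ether with NCS should stop at the monochloride without touching the vinyl group, the acetal or C5.

Step 4
Reactants: 8 (4S)-1-chloro-4-(dimethoxymethyl)-4-methylhex-5-en-2-one
Product: 10 (4S)-1,1-dichloro-4-(dimethoxymethyl)-4-methylhex-5-en-2-one, via chloro silyl enol ether 9 (not isolated)
Conditions: Me3SiCl, then LiN(SiMe3)2 (in situ trapping), THF, −78 °C; pentane/cold aq. NaHCO3 wash, crude carried on; NCS, CH2Cl2, 23 °C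
Reagents that add atoms: N-chlorosuccinimide, O=C1CCC(=O)N1Cl; chlorotrimethylsilane, C[Si](C)(C)Cl (silyl group of 9 only)
Why: The CH2Cl protons are now the most acidic and the least hindered, so amide base with in situ silylation gives the chloro enol silane before the enolate can self-condense, and a second α-halogenation of a silyl enol ether with NCS delivers the CHCl2 ketone.

Step 5
Reactants: 10 (4S)-1,1-dichloro-4-(dimethoxymethyl)-4-methylhex-5-en-2-one
Product: 12 (2S,4R,5R)-2,4-dichloro-5-(dimethoxymethyl)-5-methylcyclohexan-1-one, via C2-epimeric dichloroketone 11 (not isolated)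
Conditions: CuCl2 (10 mol %), tris(2-pyridylmethyl)amine (TPMA, 11 mol %), Et4NBF4 (0.1 M), MeCN (0.02 M in 10), 40 °C, N2, divided cell, Pt-gauze cathode held at the half-wave potential of the [Cu(TPMA)Cl]+ couple; then iPr2NEt (0.3 equiv), 23 °C; recovered 11 is re-equilibrated
Reagents that add atoms: none
Why: Monovalent [Cu(TPMA)]+ made at the cathode abstracts one chlorine of the CHCl2 group, the electrophilic α-chloro-α-keto radical adds to the CH2 terminus of the vinyl group (C2–C3), and the secondary C4 radical takes chlorine from divalent [Cu(TPMA)Cl]+ (C4–Cl), so the step is a redox-neutral isomerisation in which the cathode only restores activator lost to termination. The closest known reactions are copper-catalysed chlorine-atom-transfer radical cyclisations of α-polychloro amides, esters and α-chloro-β-keto esters, including the electrochemically mediated form with the same CuCl2/TPMA couple. The cyclohexanone ring closes 6-endo-trig, because a 2-oxohex-5-enyl radical carries its sp2 carbonyl carbon inside the forming ring, which strains the 5-exo transition state, and 5-exo attack would also have to occur at the alkene carbon bonded to quaternary C5. C4 is set in the chlorine transfer: in the chair-like radical with the branched dimethoxymethyl group equatorial and the methyl group axial, the face syn to the axial methyl is closed, so chlorine should enter axially from the other face, cis to the acetal. C2 should emerge mainly as epimer 11 (chloride equatorial in that chair) and is then set by amine-catalysed enolisation, which leads to 12, the only isomer that can hold both chlorides equatorial and the one a polar medium should favour. The step needs activation of CHCl2 ahead of the monochloro ketone product and the unactivated C4–Cl bond, which the two geminal chlorines next to the carbonyl group secure, while dilution suppresses intermolecular addition.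

Step 6
Reactants: 12 (2S,4R,5R)-2,4-dichloro-5-(dimethoxymethyl)-5-methylcyclohexan-1-one
Product: 13 (1R,2R,4S)-2,4-dichloro-1-(dimethoxymethyl)-1-methyl-5-methylidenecyclohexane (C1=CH2 in violacene numbering)
Conditions: Cp2TiMe2 (3 equiv), toluene, 65 °C, dark
Reagents that add atoms: dimethyltitanocene, C[Ti+2]C.c1cc[cH-]c1.c1cc[cH-]c1
Why: Petasis methylenation: Cp2Ti=CH2 formed thermally from Cp2TiMe2 adds [2+2] to the ketone and cycloreverts, and because it is non-basic it should spare the epimerisable C2–Cl centre (no enolisation, no Favorskii path) and the acetal.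

Step 7
Reactants: 13 (1R,2R,4S)-2,4-dichloro-1-(dimethoxymethyl)-1-methyl-5-methylidenecyclohexane
Product: 14 (3R,4S,6R,7R)-4,6-dichloro-7-(dimethoxymethyl)-7-methyl-1-oxaspiro[2.5]octane (oxirane oxygen trans to C2–Cl and to the acetal)
Conditions: dimethyldioxirane (acetone solution), CH2Cl2, 0 °C
Reagents that add atoms: dimethyldioxirane, CC1(C)OO1
Why: Concerted dioxirane epoxidation under neutral conditions: in the chair that keeps both ring chlorides equatorial the C5 acetal is axial and screens the axial face of C1=CH2, so oxygen should arrive from the equatorial face and fix the C1–O bond on the side opposite to the acetal.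

Step 8
Reactants: 14 (3R,4S,6R,7R)-4,6-dichloro-7-(dimethoxymethyl)-7-methyl-1-oxaspiro[2.5]octane
Product: 16 (1R,2R,4S,5S)-2,4,5-trichloro-5-(hydroxymethyl)-1-methylcyclohexane-1-carbaldehyde, via chlorohydrin acetal 15 (not isolated)
Conditions: HCl (4 M in dioxane), CH2Cl2, −20 °C; then H2O/THF, 23 °C
Reagents that add atoms: hydrogen chloride, Cl; water, O
Why: Acid-promoted opening of a 2,2-disubstituted epoxide: chloride attacks the protonated oxirane at tertiary C1 opposite to the C1–O bond (borderline SN2, inversion), which places C1–Cl axial and cis to C2–Cl with CH2OH equatorial, and the same acid hydrolyses the dimethyl acetal to the aldehyde once water is added.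

Step 9
Reactants: 16 (1R,2R,4S,5S)-2,4,5-trichloro-5-(hydroxymethyl)-1-methylcyclohexane-1-carbaldehyde
Product: 17 [(1S,2S,4R,5R)-1,2,4-trichloro-5-[(E)-2-chloroethenyl]-5-methylcyclohexyl]methanol
Conditions: CrCl2 (8 equiv), CHCl3 (3 equiv), THF, 65 °C
Reagents that add atoms: chloroform, ClC(Cl)Cl
Why: Takai olefination: the geminal dichromium carbenoid from CHCl3 and CrCl2 adds to the aldehyde and eliminates to the (E)-chloroalkene, the bulk of quaternary C5 reinforcing the E preference, while unactivated alkyl chlorides and the free hydroxyl are tolerated; the step precedes bromination because divalent chromium would reduce a vicinal bromochloride.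

Step 10
Reactants: 17 [(1S,2S,4R,5R)-1,2,4-trichloro-5-[(E)-2-chloroethenyl]-5-methylcyclohexyl]methanol
Product: 18 violacene, (1R,2S,4R,5R)-1-(bromomethyl)-1,2,4-trichloro-5-[(E)-2-chloroethenyl]-5-methylcyclohexane
Conditions: CBr4, PPh3, CH2Cl2, 0 → 40 °C
Reagents that add atoms: carbon tetrabromide, BrC(Br)(Br)Br
Why: Appel reaction: the primary alcohol is activated as its alkoxyphosphonium salt and displaced by bromide at CH2, a hindered but stereochemically innocent substitution under neutral conditions that leaves the four chlorides and the alkene geometry untouched.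

## Compound list

1 | 1,1-dimethoxypropan-2-one | CC(=O)C(OC)OC | starting material
2 | diethyl (2-oxopropyl)phosphonate | CCOP(=O)(CC(C)=O)OCC | starting material
3 | (3E)-5,5-dimethoxy-4-methylpent-3-en-2-one | CC(=O)/C=C(\C)C(OC)OC | intermediate
4 | vinylmagnesium bromide | C=C[Mg]Br | starting material
5 | diisobutyl(vinyl)aluminium | C=C[Al](CC(C)C)CC(C)C | intermediate
6 | (4S)-4-(dimethoxymethyl)-4-methylhex-5-en-2-one | C=C[C@](C)(CC(C)=O)C(OC)OC | intermediate
7 | (4S)-4-(dimethoxymethyl)-4-methyl-2-(trimethylsilyloxy)hexa-1,5-diene | C=C[C@](C)(CC(=C)O[Si](C)(C)C)C(OC)OC | intermediate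
8 | (4S)-1-chloro-4-(dimethoxymethyl)-4-methylhex-5-en-2-one | C=C[C@](C)(CC(=O)CCl)C(OC)OC | intermediate
9 | (1Z,4S)-1-chloro-4-(dimethoxymethyl)-4-methyl-2-(trimethylsilyloxy)hexa-1,5-diene (enol geometry of no consequence) | C=C[C@](C)(C/C(=C/Cl)O[Si](C)(C)C)C(OC)OC | intermediate
10 | (4S)-1,1-dichloro-4-(dimethoxymethyl)-4-methylhex-5-en-2-one | C=C[C@](C)(CC(=O)C(Cl)Cl)C(OC)OC | intermediate
11 | (2R,4R,5R)-2,4-dichloro-5-(dimethoxymethyl)-5-methylcyclohexan-1-one | C[C@]1(C(OC)OC)CC(=O)[C@H](Cl)C[C@H]1Cl | intermediate
12 | (2S,4R,5R)-2,4-dichloro-5-(dimethoxymethyl)-5-methylcyclohexan-1-one | C[C@]1(C(OC)OC)CC(=O)[C@@H](Cl)C[C@H]1Cl | intermediate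
13 | (1R,2R,4S)-2,4-dichloro-1-(dimethoxymethyl)-1-methyl-5-methylidenecyclohexane | C[C@]1(C(OC)OC)CC(=C)[C@@H](Cl)C[C@H]1Cl | intermediate
14 | (3R,4S,6R,7R)-4,6-dichloro-7-(dimethoxymethyl)-7-methyl-1-oxaspiro[2.5]octane | C[C@]1(C(OC)OC)C[C@@]2(CO2)[C@@H](Cl)C[C@H]1Cl | intermediate
15 | [(1S,2S,4R,5R)-1,2,4-trichloro-5-(dimethoxymethyl)-5-methylcyclohexyl]methanol | C[C@]1(C(OC)OC)C[C@](Cl)(CO)[C@@H](Cl)C[C@H]1Cl | intermediate
16 | (1R,2R,4S,5S)-2,4,5-trichloro-5-(hydroxymethyl)-1-methylcyclohexane-1-carbaldehyde | C[C@]1(C=O)C[C@](Cl)(CO)[C@@H](Cl)C[C@H]1Cl | intermediate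
17 | [(1S,2S,4R,5R)-1,2,4-trichloro-5-[(E)-2-chloroethenyl]-5-methylcyclohexyl]methanol | C[C@]1(/C=C/Cl)C[C@](Cl)(CO)[C@@H](Cl)C[C@H]1Cl | intermediate
18 | violacene, (1R,2S,4R,5R)-1-(bromomethyl)-1,2,4-trichloro-5-[(E)-2-chloroethenyl]-5-methylcyclohexane | C[C@]1(/C=C/Cl)C[C@](Cl)(CBr)[C@@H](Cl)C[C@H]1Cl | target

## Step count and risks

Total step count: 10. Longest linear sequence: 10 steps (from 1 or 2).

**Step 5 (key step).**
- What may go wrong: chlorine may return to the C4 radical with little face preference, because the two chair forms of the radical lie close in energy. Material can also be lost through 5-exo closure, 1,5-hydrogen transfer from the acetal C–H to the electrophilic radical, reduction of that radical before it cyclises, or an incomplete C2 equilibration.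
- Fallback: an ionic closure of the same C2–C3 bond that sets out from 6 and comes back at 12.
- The vinyl group of 6 is dichlorinated with Et4NCl3 in CH2Cl2 to (4R,5S)-5,6-dichloro-4-(dimethoxymethyl)-4-methylhexan-2-one F1. No face control is expected, so it must be separated from (4R,5R)-5,6-dichloro-4-(dimethoxymethyl)-4-methylhexan-2-one F2.
- The kinetic methyl enolate of F1 (LiN(iPr)2, THF/DMPU, −78 → 0 °C) displaces the primary chloride 6-exo-tet to give (3R,4R)-4-chloro-3-(dimethoxymethyl)-3-methylcyclohexan-1-one F3.
- Kinetic deprotonation of F3 at the CH2 remote from the quaternary carbon and quenching of the enolate with p-toluenesulfonyl chloride installs C2–Cl. Amine equilibration as in step 5 then leads through 11 to 12.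

**Step 8.**
- What may go wrong: chloride may attack the open CH2 terminus of the oxirane, because C2–Cl withdraws electron density from C1. The opening may also lose its inversion (free cation, hydride shift to an aldehyde), since the axial C5 substituent hinders the required approach.
- Fallback: a bromonium ion in place of the oxirane, setting out from 13 and coming back at 18.
- Markovnikov bromochlorination of 13 with N-bromosuccinimide and ClTi(OiPr)3 in CH2Cl2/hexane at −20 °C puts bromine on the less hindered face and chloride on C1. This gives (1R,2S,4R,5R)-1-(bromomethyl)-1,2,4-trichloro-5-(dimethoxymethyl)-5-methylcyclohexane F4.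
- Aqueous HCl in THF frees (1R,2R,4S,5R)-5-(bromomethyl)-2,4,5-trichloro-1-methylcyclohexane-1-carbaldehyde F5.
- Divalent chromium would reduce the vicinal bromochloride, so the chlorovinyl group is built without it. Ohira–Bestmann homologation (dimethyl (1-diazo-2-oxopropyl)phosphonate, K2CO3, MeOH) gives (1R,2S,4R,5R)-1-(bromomethyl)-1,2,4-trichloro-5-ethynyl-5-methylcyclohexane F6.
- Syn hydrozirconation with Cp2Zr(H)Cl gives the (E)-alkenylzirconocene chloride F7, and N-chlorosuccinimide converts it with retention into 18.

**Step 2.**
- What may go wrong: catalyst control over the enone faces may be weak for the parent vinyl group. Residual magnesium salts may open a racemic background path, isobutyl transfer or 1,2-addition may compete, and the aluminium Lewis acid may attack the acetal.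
- Fallback: auxiliary control with separable diastereomers, setting out from 3 and coming back at 6.
- Transacetalisation of 3 (pyridinium p-toluenesulfonate, toluene, molecular sieves) with threo-hydrobenzoin, of the handedness that delivers the (4S)-ketone in the following addition, gives (3E)-4-(trans-4,5-diphenyl-1,3-dioxolan-2-yl)pent-3-en-2-one F8.
- Copper-catalysed conjugate addition of 4 (CuI, 10 mol %, THF, −40 °C) next to the C2-symmetric acetal gives (4S)-4-(trans-4,5-diphenyl-1,3-dioxolan-2-yl)-4-methylhex-5-en-2-one F9. Chromatography frees it from (4R)-4-(trans-4,5-diphenyl-1,3-dioxolan-2-yl)-4-methylhex-5-en-2-one F10, so enantiopurity no longer depends on the selectivity.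
- Acid-catalysed exchange (MeOH, HC(OMe)3, p-toluenesulfonic acid, then a brief mild aqueous wash to return any ketal) gives 6.

## Further compounds

F1 | step 5 | (4R,5S)-5,6-dichloro-4-(dimethoxymethyl)-4-methylhexan-2-one | C[C@](C(OC)OC)(CC(C)=O)[C@H](Cl)CCl
F2 | step 5 | (4R,5R)-5,6-dichloro-4-(dimethoxymethyl)-4-methylhexan-2-one | C[C@](C(OC)OC)(CC(C)=O)[C@@H](Cl)CCl
F3 | step 5 | (3R,4R)-4-chloro-3-(dimethoxymethyl)-3-methylcyclohexan-1-one | C[C@]1(C(OC)OC)CC(=O)CC[C@H]1Cl
F4 | step 8 | (1R,2S,4R,5R)-1-(bromomethyl)-1,2,4-trichloro-5-(dimethoxymethyl)-5-methylcyclohexane | C[C@]1(C(OC)OC)C[C@](Cl)(CBr)[C@@H](Cl)C[C@H]1Cl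
F5 | step 8 | (1R,2R,4S,5R)-5-(bromomethyl)-2,4,5-trichloro-1-methylcyclohexane-1-carbaldehyde | C[C@]1(C=O)C[C@](Cl)(CBr)[C@@H](Cl)C[C@H]1Cl
F6 | step 8 | (1R,2S,4R,5R)-1-(bromomethyl)-1,2,4-trichloro-5-ethynyl-5-methylcyclohexane | C[C@]1(C#C)C[C@](Cl)(CBr)[C@@H](Cl)C[C@H]1Cl
F7 | step 8 | (E)-alkenylzirconocene chloride from F6 | C[C@]1(/C=C/[Zr+2]Cl)C[C@](Cl)(CBr)[C@@H](Cl)C[C@H]1Cl.c1cc[cH-]c1.c1cc[cH-]c1
F8 | step 2 | (3E)-4-(trans-4,5-diphenyl-1,3-dioxolan-2-yl)pent-3-en-2-one (one enantiomer; hydrobenzoin stereocentres left unspecified in the SMILES of F8–F10) | CC(=O)/C=C(\C)C1OC(c2ccccc2)C(c2ccccc2)O1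
F9 | step 2 | (4S)-4-(trans-4,5-diphenyl-1,3-dioxolan-2-yl)-4-methylhex-5-en-2-one | C=C[C@](C)(CC(C)=O)C1OC(c2ccccc2)C(c2ccccc2)O1
F10 | step 2 | (4R)-4-(trans-4,5-diphenyl-1,3-dioxolan-2-yl)-4-methylhex-5-en-2-one | C=C[C@@](C)(CC(C)=O)C1OC(c2ccccc2)C(c2ccccc2)O1
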